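A small charge of Vy raises one question for me: how much of the Lx does it pull towards Ym and away from Jy in this flask?

| setting | eta | flask |
|---|---|---|
| Lx | 0.71 M | 0.71 M |
| Vy | 0.75 equiv | 0.500 equiv |
| Uv | 37 mM (held) | 37 mM (held) |
| remark | run made earlier |  |
| time |  | 15 d |

eta run (percent of the Lx charged)

| time / d | Ym / % | Jy / % |
|---|---|---|
| 0.250 | 6 | 5 |
| 0.417 | 4 | 4 |
| 0.833 | 12 | 15 |
| 1.67 | 19 | 28 |
| 3.00 | 25 | 40 |

(readings scatter by 1.5 percentage points)

- the numbers in the tables scatter by 1.5 percentage points (one standard deviation)
- at the start none of Uv is in solution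

- share of Ym in Ym plus Jy at 3.0 h
- share of Ym in Ym plus Jy at 15 d
- which of Ym and Jy there is more of at 15 d

1. I assume that Jy forms steadily, with Uv held, and that Ym forms in step with the Vy still present. With amounts counted per Lx charged, the log of Vy charged over Vy left then equals a constant times Jy. The eta reading at 3.00 d gives 1.01 for the split number, the Ym made per Jy made per equivalent of Vy present, a selectivity factor.

2. I treat Ym as a correction to Jy. If Jy took the whole of the Lx, the flask would hold 31.9% Ym. But that Ym comes out of Jy, so I put the lower Jy back and get 24.9%. This overshoots, so I repeat it: 26.6%, then 26.2%. Counting Ym and Jy together as the whole Lx, my estimate of the late share is about 26.2%.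

3. Is the Lx finished by then? The eta reading at 3.00 d gives a pseudo-first-order rate of 0.350 d⁻¹. Carried over to this flask, that rate gives my estimate of 0.525% of the Lx left at 15 d.

4. The early share needs a different number. The first two eta readings pooled give Ym over Jy of 1.11, above the 0.760 that the split number gives for the start of the eta run. Scaling that ratio to this flask's Vy gives 0.741, a share of 42.6%. I hold this loosely, since each reading scatters by 1.5 percentage points and they stand later than 3.0 h.

5. The forecast gives 50% early, on the ground that “Uv is still dissolving, so Jy lags”, and 26% late, with Jy ahead. My early share is lower than its figure.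

6. The flask gives 41.4% at 3.0 h and 25.5% at 15 d, with Jy ahead.

    Lx → Wa (k = 2.70 × 10⁻⁴ min⁻¹)
    Qi + Wa → Jy (k = 0.660 M⁻¹ min⁻¹)
    Vy + Wa → Ym (k = 0.0270 M⁻¹ min⁻¹)
    Wa → Qa (k = 9.40 × 10⁻⁴ min⁻¹)
    Uv ⇌ Qi, rate k5*(csat - [Qi]) (kL = 0.0120 min⁻¹)

At 15.0 d, the flask has 0.293% of its Lx left and 50.9% of its own Vy charge. For the neighbour with 0.200 equiv of Vy, the first pass with 1.01 gives 12.7% Ym and the second gives 11.7%. That neighbour holds 11.2% Ym at 15.0 d.

Readings and results were computed with constants of no real substance; scatter was added.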